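**Retrosynthetic overview**
- Endgame: the sinapyl (E)-CH=CH–CH2OH arm comes from a ring-B aldehyde by Wittig olefination and hydride reduction; the same hydride removes the aryl acetate.
- C9–OH comes from oxidative cleavage (ozonolysis, reductive work-up) of a vinyl group.
- Key C7–C8 bond: vanillin acetate (electrophilic CHO) plus a (Z)-γ-aryloxyallylborane, in which the oxygen-bearing allyl-ether carbon reacts as an α-aryloxy carbanion (reversed polarity). One chair transition state sets both stereocentres (syn, 7R,8R), with the 8-O-4′ aryl ether already in place.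
- The allyl ether comes from syringaldehyde and allyl bromide, with the aldehyde masked as a dioxolane.
- No ring is built: both arenes are bought; the dioxolane is a temporary protecting group.

Assumption: the SMILES is read as the (7R,8R)-threo isomer; sec-BuLi and (−)-Ipc2BOMe are numbered because their atoms appear in the unisolated intermediates of step 3.

**Step 1**
Reactants: 1 syringaldehyde (4-hydroxy-3,5-dimethoxybenzaldehyde); 2 allyl bromide
Product: 3 3,5-dimethoxy-4-(prop-2-en-1-yloxy)benzaldehyde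
Conditions: K2CO3, DMF, 60 °C
Reagents that add atoms: none
Why: Williamson ether synthesis; the acidic phenoxide (para-CHO) is alkylated by the unhindered allylic bromide (SN2) despite the two flanking OMe groups, and no stereocentre is formed.

**Step 2**
Reactants: 3 3,5-dimethoxy-4-(prop-2-en-1-yloxy)benzaldehyde
Product: 4 2-[3,5-dimethoxy-4-(prop-2-en-1-yloxy)phenyl]-1,3-dioxolane
Conditions: HOCH2CH2OH, cat. TsOH, toluene, reflux (Dean–Stark)
Reagents that add atoms: ethylene glycol, OCCO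
Why: Acid-catalysed acetalisation driven by azeotropic water removal masks the aldehyde against sec-BuLi, the allylborane and borane; both ortho positions are blocked and 110 °C is far below Claisen temperatures, and no stereocentre is formed.

**Step 3**
Reactants: 4 2-[3,5-dimethoxy-4-(prop-2-en-1-yloxy)phenyl]-1,3-dioxolane; 5 sec-butyllithium; 6 (−)-B-methoxydiisopinocampheylborane (from (+)-α-pinene); 7 vanillin acetate (4-formyl-2-methoxyphenyl acetate)
Product: 12 4-[(1R,2R)-2-[4-(1,3-dioxolan-2-yl)-2,6-dimethoxyphenoxy]-1-hydroxybut-3-en-1-yl]-2-methoxyphenyl acetate, via allyllithium 8 (not isolated), via lithium borate 9 (not isolated), via allylborane 10 (not isolated), via borinate ester 11 (not isolated)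
Conditions: 4 (1.5 eq), s-BuLi, THF, −78 °C; (−)-Ipc2BOMe, −78 °C; BF3·OEt2 then 7 (1.0 eq), −78 °C, 4 h; H2NCH2CH2OH, Et2O, 0 °C→rt
Reagents that add atoms: none
Why: Brown asymmetric γ-alkoxyallylboration used as a polarity-reversed C–C bond formation: deprotonation α to oxygen gives the O→Li-chelated (Z)-oxyallyl anion 8, boron traps the terminus (9), BF3 removes methoxide to give 10, and the Zimmerman–Traxler chair allyl transfer to 7 makes the oxygen-bearing carbon the nucleophile, joining two normally electrophilic C–O carbons; the Z geometry gives the syn (threo) pair and the d-Ipc ligands direct attack on the si face of the aldehyde, setting 7R and with it 8R (expected dr >95:5 and ee about 90 % by analogy with allyl methyl, MOM and p-methoxyphenyl ethers, upgradable by recrystallising 12 or 15).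

**Step 4**
Reactants: 12 4-[(1R,2R)-2-[4-(1,3-dioxolan-2-yl)-2,6-dimethoxyphenoxy]-1-hydroxybut-3-en-1-yl]-2-methoxyphenyl acetate
Product: 15 4-[(1R,2R)-2-(4-formyl-2,6-dimethoxyphenoxy)-1,3-dihydroxypropyl]-2-methoxyphenyl acetate, via ozonide 13 (not isolated), via diol acetal 14 (not isolated)
Conditions: O3, CH2Cl2, −78 °C (Sudan Red 7B end-point); BH3·SMe2, −78 °C→rt; MeOH; 1 M HCl, THF, rt
Reagents that add atoms: ozone, O=[O+][O-]; water, O
Why: Ozonolysis with reductive work-up: the terminal vinyl is the only alkene and out-competes the arenes under dye-controlled dosing, BH3·SMe2 reduces the ozonide directly to the primary alcohol without base (so the epimerisable, retro-aldol-prone α-aryloxy-β-hydroxy aldehyde is never exposed and the aryl acetate survives), and dilute aqueous acid then hydrolyses the electron-rich aryl dioxolane; C7 and C8 are untouched.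

**Step 5**
Reactants: 15 4-[(1R,2R)-2-(4-formyl-2,6-dimethoxyphenoxy)-1,3-dihydroxypropyl]-2-methoxyphenyl acetate; 16 ethyl (triphenylphosphoranylidene)acetate
Product: 18 (1R,2R)-1-(4-hydroxy-3-methoxyphenyl)-2-[4-[(E)-3-hydroxyprop-1-en-1-yl]-2,6-dimethoxyphenoxy]propane-1,3-diol (target), via cinnamate ester 17 (not isolated)
Conditions: 16 (1.05 eq), toluene/CH2Cl2, 60 °C; then DIBAL-H (9 eq), −78→0 °C; Rochelle salt
Reagents that add atoms: none
Why: Wittig olefination with a stabilised ylide gives the (E)-cinnamate (E:Z >95:5) under neutral conditions that tolerate the free diol, and DIBAL-H added to the same flask does the 1,2-reduction of the enoate to the allylic alcohol while reductively cleaving the aryl acetate (the standard endgame for coniferyl and sinapyl alcohols); no stereocentre is touched and the alkene geometry is fixed in the Wittig stage.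

**Compound list**
1 | syringaldehyde (4-hydroxy-3,5-dimethoxybenzaldehyde) | COc1cc(C=O)cc(OC)c1O | starting material
2 | allyl bromide | C=CCBr | starting material
3 | 3,5-dimethoxy-4-(prop-2-en-1-yloxy)benzaldehyde | COc1cc(C=O)cc(OC)c1OCC=C | intermediate
4 | 2-[3,5-dimethoxy-4-(prop-2-en-1-yloxy)phenyl]-1,3-dioxolane | COc1cc(C2OCCO2)cc(OC)c1OCC=C | intermediate
5 | sec-butyllithium | [Li]C(C)CC | starting material
6 | (−)-B-methoxydiisopinocampheylborane (d-Ipc, from (+)-α-pinene) | COB([C@@H]1C[C@@H]2C[C@H]([C@H]1C)C2(C)C)[C@@H]1C[C@@H]2C[C@H]([C@H]1C)C2(C)C | starting material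
7 | vanillin acetate (4-formyl-2-methoxyphenyl acetate) | COc1cc(C=O)ccc1OC(C)=O | starting material
8 | (Z)-3-[4-(1,3-dioxolan-2-yl)-2,6-dimethoxyphenoxy]prop-2-en-1-yllithium | COc1cc(C2OCCO2)cc(OC)c1O/C=C\C[Li] | intermediate
9 | lithium [(Z)-3-aryloxyallyl](methoxy)bis(d-isopinocampheyl)borate (aryl = 4-(1,3-dioxolan-2-yl)-2,6-dimethoxyphenyl) | [Li+].CO[B-](C/C=C\Oc1c(OC)cc(C2OCCO2)cc1OC)([C@@H]1C[C@@H]2C[C@H]([C@H]1C)C2(C)C)[C@@H]1C[C@@H]2C[C@H]([C@H]1C)C2(C)C | intermediate
10 | [(Z)-3-aryloxyallyl]bis(d-isopinocampheyl)borane (same aryl) | COc1cc(C2OCCO2)cc(OC)c1O/C=C\CB([C@@H]1C[C@@H]2C[C@H]([C@H]1C)C2(C)C)[C@@H]1C[C@@H]2C[C@H]([C@H]1C)C2(C)C | intermediate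
11 | bis(d-isopinocampheyl)borinate ester of 12 (B on the C7 oxygen) | COc1cc([C@@H](OB([C@@H]2C[C@@H]3C[C@H]([C@H]2C)C3(C)C)[C@@H]2C[C@@H]3C[C@H]([C@H]2C)C3(C)C)[C@@H](C=C)Oc2c(OC)cc(C3OCCO3)cc2OC)ccc1OC(C)=O | intermediate
12 | 4-[(1R,2R)-2-[4-(1,3-dioxolan-2-yl)-2,6-dimethoxyphenoxy]-1-hydroxybut-3-en-1-yl]-2-methoxyphenyl acetate | COc1cc([C@@H](O)[C@@H](C=C)Oc2c(OC)cc(C3OCCO3)cc2OC)ccc1OC(C)=O | intermediate
13 | secondary ozonide (1,2,4-trioxolane) of 12, C7/C8 geometry unchanged, trioxolane carbon as a mixture | COc1cc([C@@H](O)[C@@H](C2OCOO2)Oc2c(OC)cc(C3OCCO3)cc2OC)ccc1OC(C)=O | intermediate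
14 | 4-[(1R,2R)-2-[4-(1,3-dioxolan-2-yl)-2,6-dimethoxyphenoxy]-1,3-dihydroxypropyl]-2-methoxyphenyl acetate | COc1cc([C@@H](O)[C@@H](CO)Oc2c(OC)cc(C3OCCO3)cc2OC)ccc1OC(C)=O | intermediate
15 | 4-[(1R,2R)-2-(4-formyl-2,6-dimethoxyphenoxy)-1,3-dihydroxypropyl]-2-methoxyphenyl acetate | COc1cc([C@@H](O)[C@@H](CO)Oc2c(OC)cc(C=O)cc2OC)ccc1OC(C)=O | intermediate
16 | ethyl (triphenylphosphoranylidene)acetate | CCOC(=O)C=P(c1ccccc1)(c1ccccc1)c1ccccc1 | starting material
17 | ethyl (E)-3-[4-[(1R,2R)-1-(4-acetoxy-3-methoxyphenyl)-1,3-dihydroxypropan-2-yl]oxy-3,5-dimethoxyphenyl]prop-2-enoate | COc1cc([C@@H](O)[C@@H](CO)Oc2c(OC)cc(/C=C/C(=O)OCC)cc2OC)ccc1OC(C)=O | intermediate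
18 | (1R,2R)-1-(4-hydroxy-3-methoxyphenyl)-2-[4-[(E)-3-hydroxyprop-1-en-1-yl]-2,6-dimethoxyphenoxy]propane-1,3-diol | COc1cc([C@@H](O)[C@@H](CO)Oc2c(OC)cc(/C=C/CO)cc2OC)ccc1O | target

**Totals**
Total step count: 5. Longest linear sequence: 5 (1 → 3 → 4 → 12 → 15 → 18).

**Three steps most likely to fail**

Step 3. Risks: ring metalation competing with allylic deprotonation of the hindered ether; excess BF3 ionising the aryl acetal; the bulky 2,6-dimethoxyaryloxy group eroding ee or rate; loss of the aryl acetate to ethanolamine. Fallback, setting out from 4 and 7 and returning at 12: lithiate 4 with s-BuLi as before but quench with 2-isopropoxy-4,4,5,5-tetramethyl-1,3,2-dioxaborolane. This gives the isolable, purifiable 2-[(2Z)-3-[4-(1,3-dioxolan-2-yl)-2,6-dimethoxyphenoxy]prop-2-en-1-yl]-4,4,5,5-tetramethyl-1,3,2-dioxaborolane F1. Then allylborate 7 under chiral phosphoric acid catalysis with (S)-TRIP (5 mol %, toluene, −30 °C; the antipode of the acid that gives (R)-1-phenylbut-3-en-1-ol from benzaldehyde, sense to be confirmed on a model). Stereocontrol moves from a stoichiometric chiral borane to a catalyst, no BF3 meets the acetal, and the same chair transition state gives syn adduct 12.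

Step 4. Risks: ozone attacking the electron-rich arenes; incomplete ozonide reduction; acid damage to the benzylic alcohol during deacetalisation. Fallback, setting out from 12 and returning at 14: dihydroxylate the vinyl group (cat. OsO4, NMO, acetone/H2O) to 4-[(1R,2S)-2-[4-(1,3-dioxolan-2-yl)-2,6-dimethoxyphenoxy]-1,3,4-trihydroxybutyl]-2-methoxyphenyl acetate F2 (epimer mixture at the new carbinol, irrelevant). Cleave the terminal glycol with silica-supported NaIO4 in CH2Cl2 to 4-[(1R,2S)-2-[4-(1,3-dioxolan-2-yl)-2,6-dimethoxyphenoxy]-1-hydroxy-3-oxopropyl]-2-methoxyphenyl acetate F3. Reduce it at once with NaBH(OAc)3 (hydroxyl-directed, non-basic, spares the acetate) to diol 14; the HCl/THF hydrolysis of step 4 then gives 15.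

Step 5. Risks: the one-flask Wittig/DIBAL sequence (Ph3PO and ylide residues consuming hydride); aluminium-promoted benzylic C7–O loss once the phenoxide forms; traces of Z isomer. Fallback, setting out from 15 and returning at 18: Wittig reaction with (triphenylphosphoranylidene)acetaldehyde (toluene, 80 °C) gives the enal 4-[(1R,2R)-2-[2,6-dimethoxy-4-[(E)-3-oxoprop-1-en-1-yl]phenoxy]-1,3-dihydroxypropyl]-2-methoxyphenyl acetate F4. Luche reduction (NaBH4, CeCl3·7H2O, MeOH, 0 °C) gives 4-[(1R,2R)-1,3-dihydroxy-2-[4-[(E)-3-hydroxyprop-1-en-1-yl]-2,6-dimethoxyphenoxy]propyl]-2-methoxyphenyl acetate F5. K2CO3 in MeOH at rt removes the acetate to give 18, with no aluminium hydride involved.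

**Further compounds**
F1 | step 3 | 2-[(2Z)-3-[4-(1,3-dioxolan-2-yl)-2,6-dimethoxyphenoxy]prop-2-en-1-yl]-4,4,5,5-tetramethyl-1,3,2-dioxaborolane | COc1cc(C2OCCO2)cc(OC)c1O/C=C\CB1OC(C)(C)C(C)(C)O1
F2 | step 4 | 4-[(1R,2S)-2-[4-(1,3-dioxolan-2-yl)-2,6-dimethoxyphenoxy]-1,3,4-trihydroxybutyl]-2-methoxyphenyl acetate (C3 epimer mixture) | COc1cc([C@@H](O)[C@@H](C(O)CO)Oc2c(OC)cc(C3OCCO3)cc2OC)ccc1OC(C)=O
F3 | step 4 | 4-[(1R,2S)-2-[4-(1,3-dioxolan-2-yl)-2,6-dimethoxyphenoxy]-1-hydroxy-3-oxopropyl]-2-methoxyphenyl acetate | COc1cc([C@@H](O)[C@@H](C=O)Oc2c(OC)cc(C3OCCO3)cc2OC)ccc1OC(C)=O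
F4 | step 5 | 4-[(1R,2R)-2-[2,6-dimethoxy-4-[(E)-3-oxoprop-1-en-1-yl]phenoxy]-1,3-dihydroxypropyl]-2-methoxyphenyl acetate | COc1cc([C@@H](O)[C@@H](CO)Oc2c(OC)cc(/C=C/C=O)cc2OC)ccc1OC(C)=O
F5 | step 5 | 4-[(1R,2R)-1,3-dihydroxy-2-[4-[(E)-3-hydroxyprop-1-en-1-yl]-2,6-dimethoxyphenoxy]propyl]-2-methoxyphenyl acetate | COc1cc([C@@H](O)[C@@H](CO)Oc2c(OC)cc(/C=C/CO)cc2OC)ccc1OC(C)=O
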